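**Retrosynthetic overview**
1. Target ⇐ acid-triggered loss of MeOH across C1–C2 plus cleavage of two MOM ethers from a 1-methoxytetralin hydroxy ketone. The enone is unveiled last, so C3 never sits α to a carbonyl next to a C=C.
2. That tetralin ⇐ aldehyde-only reduction of a keto aldehyde ⇐ one oxidative cascade. The C2–C3 bond joins the α-carbon of a 3-arylpropanal, reversed in polarity as its chiral enamine radical cation (an enolonium equivalent), to the α-carbon of a β-methoxyvinyl aryl ketone (both normally donor carbons). The resulting oxocarbenium ion closes C1–C8a by Friedel–Crafts attack.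
3. 3-Arylpropanal ⇐ Heck coupling of MOM-protected 4-bromo-2-methoxyphenol with allyl alcohol.
4. β-Methoxyvinyl ketone ⇐ Claisen formylation and O-methylation of MOM-protected acetovanillone.
5. Ring order: both benzene rings are bought; the only ring made is the cyclohexene ring, closed in the cascade that also sets C3 (R).

Assumption: the target stereocentre is R (CH2OH > C2 > C4 > H); locants C1–C8a are the naphthalene locants of the target; MOM = methoxymethyl, phen = 1,10-phenanthroline.

**Route**

Step 1
Reactants: 1 1-(4-hydroxy-3-methoxyphenyl)ethan-1-one (acetovanillone)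
Product: 2 1-[3-methoxy-4-(methoxymethoxy)phenyl]ethan-1-one
Conditions: MOMCl (1.3 equiv), i-Pr2NEt (1.5 equiv), CH2Cl2, 0 °C to rt
Reagents that add atoms: chloromethyl methyl ether (MOMCl), COCCl
Why: Williamson-type O-alkylation of the phenol by the reactive α-chloro ether gives a MOM ether that survives base and the later oxidant, keeps the ring electron-rich and falls off in the final acid step.

Step 2
Reactants: 2 1-[3-methoxy-4-(methoxymethoxy)phenyl]ethan-1-one
Product: 4 (E)-3-methoxy-1-[3-methoxy-4-(methoxymethoxy)phenyl]prop-2-en-1-one, via sodium enolate 3 (not isolated)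
Conditions: NaH (1.2 equiv), HCO2Me (3 equiv), THF, 0 °C to rt; then DMF, Me2SO4 (1.3 equiv), 0 °C to rt
Reagents that add atoms: methyl formate, COC=O; dimethyl sulfate, COS(=O)(=O)OC
Why: Crossed Claisen condensation with the non-enolisable formate gives the stabilised sodium enolate of the β-keto aldehyde, and the hard electrophile Me2SO4 in DMF alkylates it on the formyl oxygen (O-alkylation of a 1,3-dicarbonyl enolate) to give the E vinylogous ester.

Step 3
Reactants: 5 4-bromo-2-methoxyphenol
Product: 6 4-bromo-2-methoxy-1-(methoxymethoxy)benzene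
Conditions: MOMCl (1.3 equiv), i-Pr2NEt (1.5 equiv), CH2Cl2, 0 °C to rt
Reagents that add atoms: chloromethyl methyl ether (MOMCl), COCCl
Why: The same Williamson-type O-alkylation protects the phenol as an alkoxy-type donor, so the arene stays nucleophilic para to its methoxy group for the later ring closure.

Step 4
Reactants: 6 4-bromo-2-methoxy-1-(methoxymethoxy)benzene; 7 prop-2-en-1-ol (allyl alcohol)
Product: 8 3-[3-methoxy-4-(methoxymethoxy)phenyl]propanal
Conditions: Pd(OAc)2 (5 mol %), Bu4NCl (1 equiv), NaHCO3 (2.5 equiv), DMF, 80 °C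
Reagents that add atoms: none
Why: Heck arylation of allyl alcohol at its terminal carbon, followed by β-hydride elimination toward the carbinol carbon, gives an enol that tautomerises to the 3-arylpropanal (Heck reaction with redox isomerisation).

Step 5
Reactants: 8 3-[3-methoxy-4-(methoxymethoxy)phenyl]propanal; 4 (E)-3-methoxy-1-[3-methoxy-4-(methoxymethoxy)phenyl]prop-2-en-1-one (3 equiv, excess recovered)
Product: 10 [(3R)-3-(hydroxymethyl)-1,6-dimethoxy-7-(methoxymethoxy)-1,2,3,4-tetrahydronaphthalen-2-yl][3-methoxy-4-(methoxymethoxy)phenyl]methanone (epimers at C1/C2), via keto aldehyde 9 (not isolated)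
Conditions: (2S,5S)-5-benzyl-2-tert-butyl-3-methylimidazolidin-4-one·CF3CO2H (20 mol %), [Fe(phen)3](SbF6)3 (2.5 equiv), Na2HPO4 (2.5 equiv), DME, −30 °C; SiO2 plug; then NaBH4, EtOH/CH2Cl2, −78 °C
Reagents that add atoms: none
Why: Proposed new method: the imidazolidinone forms the E-enamine of 8, which the trivalent iron oxidant converts by one-electron oxidation into a 3π-electron radical cation (an enolonium equivalent at the aldehyde α-carbon) that adds, on the Si face left open by the benzyl group (this sets C3 as R), to the donor α-carbon of push–pull alkene 4, after which a second one-electron oxidation of the α-methoxy radical gives an oxocarbenium ion that the tethered arene captures para to its methoxy group to close the six-membered ring, and NaBH4 at −78 °C then reduces only the aldehyde (the C1 and C2 centres are mixtures but vanish in step 6); the closest known reaction types are the organo-SOMO α-enolation of aldehydes with enolsilanes and the organo-SOMO cation-terminated [4+2] of 3-arylpropanals with styrenes, 4 replacing the enolsilane or styrene.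

Step 6
Reactants: 10 [(3R)-3-(hydroxymethyl)-1,6-dimethoxy-7-(methoxymethoxy)-1,2,3,4-tetrahydronaphthalen-2-yl][3-methoxy-4-(methoxymethoxy)phenyl]methanone
Product: 11 [(3R)-7-hydroxy-3-(hydroxymethyl)-6-methoxy-3,4-dihydronaphthalen-2-yl](4-hydroxy-3-methoxyphenyl)methanone (CNP0352298.1)
Conditions: HCl (1 M in MeOH)/THF 1:1, 45 °C
Reagents that add atoms: none
Why: Acid ionises the benzylic C1 methoxy group (cation stabilised by the para methoxy group) and loss of the C2 proton gives the enone conjugated to arene and ketone (E1 β-elimination), while the same acid cleaves both MOM acetals by methanolysis, would close any uncyclised vinylogous ester from step 5 through the same oxocarbenium ion, and leaves C3 untouched because it carries no acidifying group.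

**Compound list**
1 | 1-(4-hydroxy-3-methoxyphenyl)ethan-1-one (acetovanillone) | CC(=O)c1ccc(O)c(OC)c1 | starting material
2 | 1-[3-methoxy-4-(methoxymethoxy)phenyl]ethan-1-one | CC(=O)c1ccc(OCOC)c(OC)c1 | intermediate
3 | sodium (Z)-3-[3-methoxy-4-(methoxymethoxy)phenyl]-3-oxoprop-1-en-1-olate | [Na+].[O-]/C=C\C(=O)c1ccc(OCOC)c(OC)c1 | intermediate
4 | (E)-3-methoxy-1-[3-methoxy-4-(methoxymethoxy)phenyl]prop-2-en-1-one | CO/C=C/C(=O)c1ccc(OCOC)c(OC)c1 | intermediate
5 | 4-bromo-2-methoxyphenol | COc1cc(Br)ccc1O | starting material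
6 | 4-bromo-2-methoxy-1-(methoxymethoxy)benzene | COCOc1ccc(Br)cc1OC | intermediate
7 | prop-2-en-1-ol (allyl alcohol) | C=CCO | starting material
8 | 3-[3-methoxy-4-(methoxymethoxy)phenyl]propanal | O=CCCc1ccc(OCOC)c(OC)c1 | intermediate
9 | (2R)-4,7-dimethoxy-3-[3-methoxy-4-(methoxymethoxy)benzoyl]-6-(methoxymethoxy)-1,2,3,4-tetrahydronaphthalene-2-carbaldehyde (epimers at C3/C4) | COCOc1ccc(C(=O)C2C(OC)c3cc(OCOC)c(OC)cc3C[C@H]2C=O)cc1OC | intermediate
10 | [(3R)-3-(hydroxymethyl)-1,6-dimethoxy-7-(methoxymethoxy)-1,2,3,4-tetrahydronaphthalen-2-yl][3-methoxy-4-(methoxymethoxy)phenyl]methanone (epimers at C1/C2) | COCOc1ccc(C(=O)C2C(OC)c3cc(OCOC)c(OC)cc3C[C@H]2CO)cc1OC | intermediate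
11 | [(3R)-7-hydroxy-3-(hydroxymethyl)-6-methoxy-3,4-dihydronaphthalen-2-yl](4-hydroxy-3-methoxyphenyl)methanone | COc1cc(C(=O)C2=Cc3cc(O)c(OC)cc3C[C@H]2CO)ccc1O | target

**Step count**
Total: 6 steps (step 5 is telescoped with the reduction). Longest linear sequence: 4 steps (1 → 2 → 4 → 10 → 11, or 5 → 6 → 8 → 10 → 11).

**Steps most likely to fail, with fallbacks**

Step 5 is the most likely to fail. Vinylogous ester 4 is a weak π-nucleophile, the oxocarbenium ion may lose a proton instead of being captured by the arene, and the electron-rich arene may be over-oxidised. The fallback sets out from 2 and 8 and returns at 11; it separates the asymmetric coupling from the ring closure and avoids a stoichiometric oxidant.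
- Ketone 2 is silylated (TMSOTf, Et3N, CH2Cl2, 0 °C) to the silyl enol ether trimethyl({1-[3-methoxy-4-(methoxymethoxy)phenyl]ethenyl}oxy)silane F1.
- NBS (THF, −78 to 0 °C) converts it into the bromo ketone 2-bromo-1-[3-methoxy-4-(methoxymethoxy)phenyl]ethan-1-one F2.
- Photoredox organocatalytic α-alkylation of 8 with F2 is a known enantioselective reaction in which the α-bromo ketone is the enolonium partner. Conditions: Ru(bpy)3Cl2 (bpy = 2,2'-bipyridine, 0.5 mol %), (2R,5S)-2-tert-butyl-3,5-dimethylimidazolidin-4-one trifluoromethanesulfonate (20 mol %), 2,6-lutidine, DMF, visible light. It gives the keto aldehyde (2R)-4-[3-methoxy-4-(methoxymethoxy)phenyl]-2-{[3-methoxy-4-(methoxymethoxy)phenyl]methyl}-4-oxobutanal F3.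
- NaBH4 (EtOH/CH2Cl2, −78 °C) gives the hydroxy ketone (3R)-4-hydroxy-1-[3-methoxy-4-(methoxymethoxy)phenyl]-3-{[3-methoxy-4-(methoxymethoxy)phenyl]methyl}butan-1-one F4.
- Me2NCH(OMe)2 (toluene, 90 °C) gives the enaminone (3R)-2-[(dimethylamino)methylidene]-4-hydroxy-1-[3-methoxy-4-(methoxymethoxy)phenyl]-3-{[3-methoxy-4-(methoxymethoxy)phenyl]methyl}butan-1-one F5.
- CF3CO2H in CH2Cl2, then HCl/MeOH, closes the ring by Friedel–Crafts attack of the arene on the protonated enaminone, expels dimethylamine and removes both MOM groups to give 11.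

Step 2 can fail through C-methylation or O-methylation on the ketone oxygen of enolate 3. The fallback sets out from 2 and returns at 4. Electrophilic formylation of 2 with dimethoxycarbenium tetrafluoroborate (made from HC(OMe)3 and BF3·OEt2; then i-Pr2NEt, CH2Cl2, −78 to −20 °C) gives the β-keto acetal 3,3-dimethoxy-1-[3-methoxy-4-(methoxymethoxy)phenyl]propan-1-one F6. This loses methanol on heating in toluene with catalytic pyridinium p-toluenesulfonate to give 4.

Step 4 can fail through slow oxidative addition of the electron-rich bromide, cinnamyl-alcohol and branched by-products, or aldol self-condensation of 8 in the basic medium. The fallback sets out from 6 and returns at 8.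
- Heck coupling of 6 with methyl acrylate (Pd(OAc)2, P(o-tol)3, Et3N, DMF, 100 °C) gives methyl (E)-3-[3-methoxy-4-(methoxymethoxy)phenyl]prop-2-enoate F7.
- Hydrogenation (H2, Pd/C, EtOAc) gives methyl 3-[3-methoxy-4-(methoxymethoxy)phenyl]propanoate F8.
- Partial reduction with i-Bu2AlH (CH2Cl2, −78 °C) gives 8.

**Further compounds**
F1 | step 5 | trimethyl({1-[3-methoxy-4-(methoxymethoxy)phenyl]ethenyl}oxy)silane | C=C(O[Si](C)(C)C)c1ccc(OCOC)c(OC)c1
F2 | step 5 | 2-bromo-1-[3-methoxy-4-(methoxymethoxy)phenyl]ethan-1-one | O=C(CBr)c1ccc(OCOC)c(OC)c1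
F3 | step 5 | (2R)-4-[3-methoxy-4-(methoxymethoxy)phenyl]-2-{[3-methoxy-4-(methoxymethoxy)phenyl]methyl}-4-oxobutanal | O=C[C@@H](CC(=O)c1ccc(OCOC)c(OC)c1)Cc1ccc(OCOC)c(OC)c1
F4 | step 5 | (3R)-4-hydroxy-1-[3-methoxy-4-(methoxymethoxy)phenyl]-3-{[3-methoxy-4-(methoxymethoxy)phenyl]methyl}butan-1-one | OC[C@@H](CC(=O)c1ccc(OCOC)c(OC)c1)Cc1ccc(OCOC)c(OC)c1
F5 | step 5 | (3R)-2-[(dimethylamino)methylidene]-4-hydroxy-1-[3-methoxy-4-(methoxymethoxy)phenyl]-3-{[3-methoxy-4-(methoxymethoxy)phenyl]methyl}butan-1-one | CN(C)C=C(C(=O)c1ccc(OCOC)c(OC)c1)[C@H](CO)Cc1ccc(OCOC)c(OC)c1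
F6 | step 2 | 3,3-dimethoxy-1-[3-methoxy-4-(methoxymethoxy)phenyl]propan-1-one | COC(OC)CC(=O)c1ccc(OCOC)c(OC)c1
F7 | step 4 | methyl (E)-3-[3-methoxy-4-(methoxymethoxy)phenyl]prop-2-enoate | COC(=O)/C=C/c1ccc(OCOC)c(OC)c1
F8 | step 4 | methyl 3-[3-methoxy-4-(methoxymethoxy)phenyl]propanoate | COC(=O)CCc1ccc(OCOC)c(OC)c1
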